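The seven-membered ring is closed in one operation, by vinylcarbene cyclopropanation of a siloxydiene followed by a [3,3] shift. The route has 16 steps, with a longest linear sequence of 13.

**Plan**

Numbering: the five-membered ring is C1 (angular CH3), C2 (OAc), C3, C4 (OH, i-Pr), C5 (H). The seven-membered ring is C5, C6 (O-veratroyl), C7, C8 (CH3) and C9 (epoxide), C10, C1. β is the face of the C1 methyl; all four ring-bound oxygens are β and H5 is α.
Cuts: first the two acyl C–O bonds and the epoxide oxygen, then C4–isopropyl. C8–CH3 is traced back to CO2Me and O6 to a silyl enol ether. Last come C7–C8 and C1–C10 of the seven-membered ring.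
Enabling feature: the seven-membered ring is a diene C1=C5–C6=C7 hanging on the cyclopentene ring plus a three-carbon unit C8–C9–C10. O6 makes C6=C7 an electron-rich enol ether, the C8 methyl can begin as the ester that tames a vinylcarbene, and the C8=C9 bond left behind is the epoxide site.
Forward: the five-membered ring is bought with C2–O in place, then the C1 methyl and the C6–C7 acetyl unit are added. The seven-membered ring is closed by cyclopropanation and [3,3] shift, and C4, C5, C6 and C8/C9 are finished in that order.
Stereochemistry: C2 comes from (S)-4-silyloxycyclopentenone. C1 comes from the catalyst-set cyclopropane, relayed through a boat transition state and reinforced by C2. C4 is set by addition anti to the C2 silyl ether, C5 by equilibration, C6 by chelate-controlled hydride from the α face, and C8/C9 by oxygen delivery from the 6β-hydroxyl.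

Key step: step 8

Assumption: the sense of induction of Rh2(R-DOSP)4 at C6=C7 is inferred from its usual behaviour with styrenes and vinyl ethers; if the C1 epimer prevailed, Rh2(S-DOSP)4 would replace it with nothing else changed.
Design remark: the C2 oxygen is carried from the first compound. Oxygenation next to the quaternary C1 after ring formation would arrive anti to the methyl, on the wrong face. As a β silyl ether it also steers steps 8 and 9.
Abbreviations: TBS = tert-butyldimethylsilyl, TES = triethylsilyl, Rh2(R-DOSP)4 = dirhodium tetrakis[(R)-N-(4-dodecylbenzenesulfonyl)prolinate]. Route numbering (C1–C10) is used from step 1 on.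

**Step 1**
Reactants: 1 (S)-4-(TBSO)cyclopent-2-en-1-one; 2 acetaldehyde
Product: 4 (2R,3S,4S)-4-(TBSO)-2-(1-hydroxyethyl)-3-methylcyclopentan-1-one (both carbinol epimers), via lithium enolate 3 (not isolated)
Conditions: MeLi (2 equiv), CuBr·SMe2, Et2O, −78 °C; then 2, −78 °C
Reagents that add atoms: methyllithium, [Li]C
Why: Tandem cuprate conjugate addition–aldol (three-component coupling), in which methyl adds to C1 anti to the C2 silyl ether and enolate 3 is trapped at C5 by acetaldehyde trans to the new methyl; only C2 matters later, because C1, C5 and the carbinol carbon all become sp2 in steps 2–4.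

**Step 2**
Reactants: 4 aldol
Product: 5 (3S,4S)-2-acetyl-4-(TBSO)-3-methylcyclopentan-1-one (keto–enol mixture)
Conditions: Dess–Martin periodinane (1.1 equiv), CH2Cl2, 0 °C → rt
Reagents that add atoms: none
Why: Dess–Martin oxidation of a β-hydroxy ketone to the 1,3-diketone under near-neutral conditions that leave the silyl ether and C2 untouched; no stereocentre is created.

**Step 3**
Reactants: 5 1,3-diketone
Product: 8 (S)-2-acetyl-4-(TBSO)-3-methylcyclopent-2-en-1-one, via α-phenylselanyl diketone 6 (not isolated), via selenoxide 7 (not isolated)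
Conditions: PhSeCl, pyridine, CH2Cl2, 0 °C; then 30% H2O2, 0 °C → rt
Reagents that add atoms: none
Why: Selenoxide syn-elimination after selenenylation of the 1,3-dicarbonyl at C5, in which selenium enters trans to the C1 methyl and hence cis to H1, the only β-hydrogen, so that C1=C5 forms regiospecifically.

**Step 4**
Reactants: 8 acetyl enone
Product: 9 (S)-4-(TBSO)-2-[1-(TBSO)vinyl]-3-methylcyclopent-2-en-1-one
Conditions: TBSOTf (1.1 equiv), Et3N, CH2Cl2, −78 → 0 °C
Reagents that add atoms: tert-butyldimethylsilyl triflate, CC(C)(C)[Si](C)(C)OS(=O)(=O)C(F)(F)F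
Why: Soft enolisation with silyl triflate and amine, where kinetic α′-deprotonation of the twisted, more accessible acetyl group (the usual outcome for alkenyl methyl ketones) gives the cross-conjugated 2-siloxydiene, and the low temperature guards the vinylogously acidic H2 against epimerisation.

**Step 5**
Reactants: 10 methyl acetoacetate
Product: 11 methyl 2-diazo-3-oxobutanoate
Conditions: 4-acetamidobenzenesulfonyl azide, Et3N, MeCN, 0 °C → rt
Reagents that add atoms: 4-acetamidobenzenesulfonyl azide, CC(=O)Nc1ccc(cc1)S(=O)(=O)N=[N+]=[N-]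
Why: Regitz diazo transfer to an active methylene compound.

**Step 6**
Reactants: 11 diazo keto ester
Product: 12 methyl 2-diazo-3-hydroxybutanoate (racemic)
Conditions: NaBH4, MeOH, 0 °C
Reagents that add atoms: none
Why: Chemoselective borohydride reduction of the ketone beside the inert diazo ester; the racemic carbinol centre is lost in the next step.

**Step 7**
Reactants: 12 diazo alcohol
Product: 13 methyl 2-diazobut-3-enoate
Conditions: POCl3, Et3N, CH2Cl2, 0 °C → rt; kept cold in hexanes and used the same day
Reagents that add atoms: none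
Why: Dehydration by phosphorylation and E2 elimination gives the vinyldiazoacetate, which closes slowly to a pyrazole and is therefore not stored.

**Step 8**
Reactants: 9 siloxydiene; 13 methyl 2-diazobut-3-enoate
Product: 15 (1S,2S)-hydroazulene dienone ester [C1 CH3 β; C2 OTBS β; C4 ketone; C5=C6(OTBS); C8(CO2Me)=C9], via cis-divinylcyclopropane 14 (not isolated)
Conditions: Rh2(R-DOSP)4 (1 mol %), hexanes, −20 °C → rt, slow addition of 13 (3 equiv); then toluene, 100 °C
Reagents that add atoms: none
Why: Loss of N2 from 13 at the dirhodium core gives a donor–acceptor vinylcarbene whose carbene carbon C8 adds in a concerted, asynchronous [2+1] manner to the terminal C6=C7 silyl enol ether of 9, closing the three-membered ring C6–C7–C8 with the vinyl group cis to the cyclopentenyl group (14); any trans isomer can re-close through reversible heterolysis of the push–pull C6–C8 bond at the later temperature. On heating, 14 undergoes the [3,3]-sigmatropic divinylcyclopropane–cycloheptadiene shift through a boat transition state, which closes the seven-membered ring by ring expansion: C10 bonds to C1, C6–C8 breaks, and C8=C9 and C5=C6 appear. The closest known reaction type is the tandem cyclopropanation/Cope formal (4+3) annulation of vinyldiazoacetates with 2-siloxydienes under dirhodium prolinate catalysis. C1, the one new stereocentre that survives, is fixed by relay: the catalyst picks the face of C6=C7 and so the (6S,8R) cyclopropane, the boat geometry then lets C10 reach only one face of C1=C5, and that face is also anti to the C2 silyl ether, so catalyst and substrate reinforce each other. The step needs reaction at the carbene carbon and not at the vinyl terminus C10, and cyclopropanation in preference to C–H insertion or attack on the enone; the hydrocarbon solvent with a carboxylate catalyst, the nucleophilic enol ether and the electron-poor, tetrasubstituted C1=C5 secure this. The C1 methyl lies on the inside of the boat and raises the barrier, hence 100 °C, but the donor at C6, the acceptor at C8 and the electrophilic enone β-carbon C1 polarise the shift in the productive sense.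

**Step 9**
Reactants: 15 dienone ester
Product: 16 (1S,2S,4S)-tertiary carbinol [C4 OH β and i-Pr α; C5=C6(OTBS) and C8 ester retained]
Conditions: i-PrLi, CeCl3, THF, −78 °C; NaHCO3 work-up, Et3N-washed silica
Reagents that add atoms: isopropyllithium, [Li]C(C)C
Why: Organocerium 1,2-addition, in which the weakly basic, oxophilic reagent adds to the enone carbonyl C4 faster than to the α-branched enoate and without enolisation towards C3 (which would expel the C2 silyloxy group), approaching from the α face opposite the C2 silyl ether and the C1 methyl to set 4S.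

**Step 10**
Reactants: 16 carbinol silyl enol ether
Product: 19 (1S,2S,4S,5S)-trans-fused β-hydroxy ketone [C6 ketone; H5 α; C8 ester retained], via tetrabutylammonium enolate 17 (not isolated), via cis-fused C5 epimer 18 (not isolated)
Conditions: TBAF (1.05 equiv), AcOH, THF, 0 °C; then DBU (0.2 equiv), toluene, rt
Reagents that add atoms: none
Why: Fluoride protodesilylation cleaves the enol Si–O bond far faster than the neopentyl C2 silyl ether, and amine-base epimerisation then drains the kinetic ketone 18 into 19, which is favoured because C6 sits cis to the small C4 hydroxyl (hydrogen-bonded to the ketone) and not cis to isopropyl, while the C8 ester keeps C8=C9 from moving into conjugation with the ketone.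

**Step 11**
Reactants: 19 keto ester
Product: 20 (1S,2S,4S,5R,6S)-triol [C4 OH; C6 OH β; C8 CH2OH; C2 OTBS]
Conditions: i-Bu2AlH (6 equiv), THF, −78 → −20 °C
Reagents that add atoms: none
Why: Chelation-controlled syn-1,3-diol reduction, in which the C4 aluminium alkoxide ties up the C6 carbonyl so that external hydride adds from the α face away from the angular methyl to give the 6β alcohol, while excess reagent takes the enoate to the allylic alcohol by 1,2-reduction.

**Step 12**
Reactants: 20 triol
Product: 22 (1S,2S,4S,5R,6S)-diol with C8 methyl [C8(CH3)=C9; C4 OH; C6 OH β; C2 OTBS], via allylic mesylate 21 (not isolated)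
Conditions: MsCl (1.05 equiv), Et3N, THF, −40 °C; then LiEt3BH, −40 → 0 °C
Reagents that add atoms: none
Why: Selective sulfonylation of the primary allylic alcohol and SN2 hydride displacement turn CH2OH into the C8 methyl without allylic transposition; the other two hydroxyls only form borate salts and no stereocentre changes.

**Step 13**
Reactants: 22 homoallylic alcohol
Product: 23 (1S,2S,4S,5R,6S,8R,9S)-8β,9β-epoxide
Conditions: VO(acac)2 (cat.), t-BuOOH, CH2Cl2, 0 °C → rt
Reagents that add atoms: tert-butyl hydroperoxide, CC(C)(C)OO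
Why: Hydroxyl-directed vanadium-catalysed epoxidation, in which the peroxide held on the homoallylic 6β-alkoxide is delivered to the β face of C8=C9 and sets 8R,9S against the steric bias of the angular methyl.

**Step 14**
Reactants: 23 epoxy diol; 24 3,4-dimethoxybenzoyl chloride
Product: 25 C6 veratrate [C2 OTBS; C4 OH free]
Conditions: Et3N, DMAP, CH2Cl2, rt
Reagents that add atoms: none
Why: DMAP-catalysed acyl transfer to the only secondary hydroxyl; the tertiary C4 hydroxyl is too hindered and the basic medium spares the epoxide.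

**Step 15**
Reactants: 25 silyl ether
Product: 26 C2 alcohol [C6 veratrate; 8β,9β-epoxide; C4 OH]
Conditions: TBAF, AcOH, THF, rt
Reagents that add atoms: none
Why: Buffered fluoride desilylation that avoids a free C2 alkoxide and so acyl migration; the epoxide is safe because every hydroxyl lies on its own β face and cannot reach its C–O bonds from the rear.

**Step 16**
Reactants: 26 C2 alcohol
Product: 27 target, (1S,2S,4S,5R,6S,8R,9S)-2-acetoxy-8,9-epoxy-4-hydroxy-6-(3,4-dimethoxybenzoyloxy)daucane
Conditions: Ac2O, pyridine, DMAP (cat.), CH2Cl2, 0 °C → rt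
Reagents that add atoms: acetic anhydride, CC(=O)OC(C)=O
Why: DMAP-catalysed acetylation of the secondary C2 alcohol, with the tertiary C4 alcohol left free, completes the target.

**Compound list**

1 | (S)-4-(tert-butyldimethylsilyloxy)cyclopent-2-en-1-one | O=C1C=C[C@@H](O[Si](C)(C)C(C)(C)C)C1 | starting material
2 | acetaldehyde | CC=O | starting material
3 | lithium (3S,4S)-4-(TBSO)-3-methylcyclopent-1-en-1-olate | [Li+].[O-]C1=C[C@H](C)[C@@H](O[Si](C)(C)C(C)(C)C)C1 | intermediate
4 | (2R,3S,4S)-4-(TBSO)-2-(1-hydroxyethyl)-3-methylcyclopentan-1-one, carbinol epimers | CC(O)[C@@H]1C(=O)C[C@H](O[Si](C)(C)C(C)(C)C)[C@H]1C | intermediate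
5 | (3S,4S)-2-acetyl-4-(TBSO)-3-methylcyclopentan-1-one, keto–enol mixture | CC(=O)C1C(=O)C[C@H](O[Si](C)(C)C(C)(C)C)[C@H]1C | intermediate
6 | 2-acetyl-2-(phenylselanyl) derivative of 5, Se trans to the ring methyl | CC(=O)[C@@]1([Se]c2ccccc2)C(=O)C[C@H](O[Si](C)(C)C(C)(C)C)[C@H]1C | intermediate
7 | selenoxide of 6 | CC(=O)[C@@]1([Se](=O)c2ccccc2)C(=O)C[C@H](O[Si](C)(C)C(C)(C)C)[C@H]1C | intermediate
8 | (S)-2-acetyl-4-(TBSO)-3-methylcyclopent-2-en-1-one | CC(=O)C1=C(C)[C@@H](O[Si](C)(C)C(C)(C)C)CC1=O | intermediate
9 | (S)-4-(TBSO)-2-[1-(TBSO)vinyl]-3-methylcyclopent-2-en-1-one | C=C(O[Si](C)(C)C(C)(C)C)C1=C(C)[C@@H](O[Si](C)(C)C(C)(C)C)CC1=O | intermediate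
10 | methyl acetoacetate | CC(=O)CC(=O)OC | starting material
11 | methyl 2-diazo-3-oxobutanoate | CC(=O)C(=[N+]=[N-])C(=O)OC | intermediate
12 | methyl 2-diazo-3-hydroxybutanoate, racemic | CC(O)C(=[N+]=[N-])C(=O)OC | intermediate
13 | methyl 2-diazobut-3-enoate | C=CC(=[N+]=[N-])C(=O)OC | intermediate
14 | methyl (1R,2S)-2-(TBSO)-2-[(3S)-3-(TBSO)-2-methyl-5-oxocyclopent-1-en-1-yl]-1-vinylcyclopropane-1-carboxylate, vinyl cis to cyclopentenyl | C=C[C@]1(C(=O)OC)C[C@]1(O[Si](C)(C)C(C)(C)C)C2=C(C)[C@@H](O[Si](C)(C)C(C)(C)C)CC2=O | intermediate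
15 | (1S,2S)-hydroazulene: C1 CH3 β, C2 OTBS β, C4 ketone, C5=C6(OTBS), C8(CO2Me)=C9 | COC(=O)C1=CC[C@]2(C)[C@@H](O[Si](C)(C)C(C)(C)C)CC(=O)C2=C(O[Si](C)(C)C(C)(C)C)C1 | intermediate
16 | (1S,2S,4S)-carbinol: as 15 with C4 OH β and isopropyl α | COC(=O)C1=CC[C@]2(C)[C@@H](O[Si](C)(C)C(C)(C)C)C[C@](O)(C(C)C)C2=C(O[Si](C)(C)C(C)(C)C)C1 | intermediate
17 | tetrabutylammonium C5=C6 enolate from 16 | COC(=O)C1=CC[C@]2(C)[C@@H](O[Si](C)(C)C(C)(C)C)C[C@](O)(C(C)C)C2=C([O-])C1.CCCC[N+](CCCC)(CCCC)CCCC | intermediate
18 | (1S,2S,4S,5R)-cis-fused C6 ketone, H5 β | COC(=O)C1=CC[C@]2(C)[C@@H](O[Si](C)(C)C(C)(C)C)C[C@](O)(C(C)C)[C@@H]2C(=O)C1 | intermediate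
19 | (1S,2S,4S,5S)-trans-fused C6 ketone, H5 α | COC(=O)C1=CC[C@]2(C)[C@@H](O[Si](C)(C)C(C)(C)C)C[C@](O)(C(C)C)[C@H]2C(=O)C1 | intermediate
20 | (1S,2S,4S,5R,6S)-triol: C4 OH, C6 OH β, C8 CH2OH, C2 OTBS | OCC1=CC[C@]2(C)[C@@H](O[Si](C)(C)C(C)(C)C)C[C@](O)(C(C)C)[C@H]2[C@@H](O)C1 | intermediate
21 | primary allylic mesylate of 20 | CS(=O)(=O)OCC1=CC[C@]2(C)[C@@H](O[Si](C)(C)C(C)(C)C)C[C@](O)(C(C)C)[C@H]2[C@@H](O)C1 | intermediate
22 | (1S,2S,4S,5R,6S)-diol: C8(CH3)=C9, C4 OH, C6 OH β, C2 OTBS | CC1=CC[C@]2(C)[C@@H](O[Si](C)(C)C(C)(C)C)C[C@](O)(C(C)C)[C@H]2[C@@H](O)C1 | intermediate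
23 | (1S,2S,4S,5R,6S,8R,9S)-8β,9β-epoxide of 22 | O[C@H]1C[C@@]2(C)O[C@H]2C[C@]2(C)[C@@H](O[Si](C)(C)C(C)(C)C)C[C@](O)(C(C)C)[C@@H]12 | intermediate
24 | 3,4-dimethoxybenzoyl chloride | COc1ccc(C(=O)Cl)cc1OC | starting material
25 | C6 veratrate of 23 | COc1ccc(C(=O)O[C@H]2C[C@@]3(C)O[C@H]3C[C@]3(C)[C@@H](O[Si](C)(C)C(C)(C)C)C[C@](O)(C(C)C)[C@@H]23)cc1OC | intermediate
26 | C2 alcohol from 25 | COc1ccc(C(=O)O[C@H]2C[C@@]3(C)O[C@H]3C[C@]3(C)[C@@H](O)C[C@](O)(C(C)C)[C@@H]23)cc1OC | intermediate
27 | CNP0330776.1 | COc1ccc(C(=O)O[C@H]2C[C@@]3(C)O[C@H]3C[C@]3(C)[C@@H](OC(C)=O)C[C@](O)(C(C)C)[C@@H]23)cc1OC | target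

**Counts**

- Total step count: 16.
- Longest linear sequence: 13 (steps 1–4 and 8–16).

**Steps most likely to fail**

**Step 8.**
- Risk: the carbene may be lost to pyrazole formation or may react through its vinyl terminus. The cross-conjugated ketone lowers the nucleophilicity of the enol ether and offers a lone pair to the carbene. The rearrangement may also stall at the cyclopropane because of the inward methyl.
- Fallback: run the annulation one oxidation level lower at C4.
- Setting out from 9, i-Bu2AlH (toluene, −78 °C) would give the C4 allylic alcohol F1. TESCl and imidazole in DMF would convert it into its triethylsilyl ether F2.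
- This more electron-rich diene would pass through the same carbene addition to the divinylcyclopropane F3 and, on warming, to the cycloheptadiene F4.
- DDQ (CH2Cl2, pH 7 buffer) would then oxidise the doubly activated allylic C4 silyl ether directly to the ketone. The route is rejoined at 15.

**Step 10.**
- Risk: epimerisation at the hindered C5 may be slower than retro-aldol opening of the five-membered ring or loss of water from the tertiary aldol.
- Fallback: block the carbinol before equilibrating.
- Setting out from 16, TESOTf and 2,6-lutidine (CH2Cl2, −78 °C) would give the C4 triethylsilyl ether F5.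
- K2CO3 in MeOH would cleave the enol silyl ether and, with retro-aldol now impossible, equilibrate C5 freely to the trans-fused silyloxy ketone F6.
- HF·pyridine buffered with pyridine (THF, 0 °C) would remove the TES group in the presence of the C2 TBS ether. The route is rejoined at 19.

**Step 9.**
- Risk: the bulky secondary organometallic may attack the enoate, transfer a β-hydride to C4, or desilylate the vinylogous silyl ester.
- Fallback: bring in the three carbons as a smaller sp2 nucleophile.
- Setting out from 15, isopropenylmagnesium bromide and CeCl3 (THF, −78 °C) would give the isopropenyl carbinol F7.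
- H2 with RhCl(PPh3)3 in benzene would saturate only the 1,1-disubstituted alkene, since the trisubstituted enoate and the tetrasubstituted enol ether are too hindered. The route is rejoined at 16.

**Further compounds**

F1 | step 8 | (1R,4S)-4-(TBSO)-3-methyl-2-[1-(TBSO)vinyl]cyclopent-2-en-1-ol | C=C(O[Si](C)(C)C(C)(C)C)C1=C(C)[C@@H](O[Si](C)(C)C(C)(C)C)C[C@H]1O
F2 | step 8 | triethylsilyl ether of F1 | C=C(O[Si](C)(C)C(C)(C)C)C1=C(C)[C@@H](O[Si](C)(C)C(C)(C)C)C[C@H]1O[Si](CC)(CC)CC
F3 | step 8 | cis-divinylcyclopropane from F2 and 13 | C=C[C@]1(C(=O)OC)C[C@]1(O[Si](C)(C)C(C)(C)C)C2=C(C)[C@@H](O[Si](C)(C)C(C)(C)C)C[C@H]2O[Si](CC)(CC)CC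
F4 | step 8 | hydroazulene as 15 with C4 H and OTES β in place of the ketone | COC(=O)C1=CC[C@]2(C)[C@@H](O[Si](C)(C)C(C)(C)C)C[C@@H](O[Si](CC)(CC)CC)C2=C(O[Si](C)(C)C(C)(C)C)C1
F5 | step 10 | C4 triethylsilyl ether of 16 | COC(=O)C1=CC[C@]2(C)[C@@H](O[Si](C)(C)C(C)(C)C)C[C@](O[Si](CC)(CC)CC)(C(C)C)C2=C(O[Si](C)(C)C(C)(C)C)C1
F6 | step 10 | C4 triethylsilyl ether of 19, trans-fused | COC(=O)C1=CC[C@]2(C)[C@@H](O[Si](C)(C)C(C)(C)C)C[C@](O[Si](CC)(CC)CC)(C(C)C)[C@H]2C(=O)C1
F7 | step 9 | isopropenyl analogue of 16, C4 OH β | COC(=O)C1=CC[C@]2(C)[C@@H](O[Si](C)(C)C(C)(C)C)C[C@](O)(C(C)=C)C2=C(O[Si](C)(C)C(C)(C)C)C1
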